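The electrophile, charged at 22 mM, couples with the nucleophile to give the target, with free base present at 1.10 equiv. The readings follow the target and nothing else.

| setting | Thursday's | Friday's | Saturday's | gamma | alpha | eta |
|---|---|---|---|---|---|---|
| electrophile | 22 mM | 22 mM | 22 mM | 22 mM | 22 mM | 22 mM |
| nucleophile | 0.23 equiv | 0.67 equiv | 1.4 equiv | 0.200 equiv | 0.600 equiv | 2.00 equiv |
| free base | 1.1 equiv | 1.1 equiv | 1.1 equiv | 1.10 equiv | 1.10 equiv | 1.10 equiv |
| remark | run made earlier | run made earlier | run made earlier |  |  |  |
| time |  |  |  | 10 h | 10 h | 10 h |

- Thursday's (time / h: target / %): 0.667: 5; 2.00: 1; 3.00: 0; 5.00: 3; 8.00: 2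
- Friday's (time / h: target / %): 0.500: 4; 1.00: 0; 2.00: 6; 4.00: 5; 8.00: 9
- Saturday's (time / h: target / %): 0.667: 2; 2.00: 7; 3.00: 13; 5.00: 18; 8.00: 19

(each reading ± 2 percentage points)

* amount of target at the end, in percent of the electrophile charged for gamma, alpha, eta, in this order
* how that number moves from the first to the last of them (rises all the way / rises, then falls / hardly changes / falls, then rises / falls all the way)

- "hardly changes" means that all values lie within two and a half points (for a concentration: within two and a half percent of the largest)

Saturday's run gained 18 % in its first 5.00 h, and ln(2) times that time over that gain gives 19.3 h. This is the time in which coupling would halve the electrophile with the nucleophile held at its charge (a pseudo-first-order view), the coupling half-life. It should scale inversely with the charge: Friday's last reading stands to Saturday's as 0.474, and the charges stand as 0.479, within the scatter.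

The ladder then has a clear order. On the first rung, Saturday's rate slows within 8.00 h, sooner than its own coupling half-life. Its last reading is 0.660 of what the early rate would give. Coupling's own use of its partners allows 0.869, so this reading, with its scatter, points to a second process.

Next come the coupling half-lives: 13.5 h for eta, 44.9 h for alpha and 135 h for gamma, ten times eta's. Assuming the slowing factor does not depend on the charge, and holding it to 10 h, this reckoning gives 3.39 %, 10.2 % and 33.9 %.

The forecast, lower at eta, reads 2 %, 10 %, 28 %, rises all the way: “A rise all the way is most likely”.

The flasks give 3.91 %, 11.0 % and 31.5 %, so the target rises all the way.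

    crystals ⇌ acid set free, rate k1*(cs1 - [acid set free]) while solid is left; crystals form when [acid set free] > cs1 (solubility = 18.0 mM, k = 2.11 h⁻¹)
    electrophile + nucleophile → acid set free + target (k = 1.40 L mol⁻¹ h⁻¹)
    acid set free + free base ⇌ salt of the base, settled at all times (K = 69.0 L mol⁻¹)
    nucleophile + acid set free ⇌ protonated nucleophile, settled at all times (K = 600 L mol⁻¹)
    electrophile ⇌ dormant form (K = 7.66, k = 0.0579 h⁻¹)

At 10.0 h the dormant form stood at 41.4 %, 39.5 % and 33.6 % in gamma, alpha and eta, a narrow spread beside a tenfold range of charge. In eta at that time, 34.9 % of the electrophile and 70.5 % of the nucleophile's charge remained, so the rate of target stood at a quarter of its start, and the coupling half-life read from Saturday's scattered readings, 13.5 h at eta's charge, comes to 19.1 h on that remaining nucleophile.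

(The data stem from a simulated flask from invented constants, noise included.)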